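The data stem from a simulated flask for an exercise, and the scatter is random.

Start from the two rests.

the same everywhere: left-handed substrate 0.80 M; right-handed substrate 0.80 M
- amber: solid reagent 0.48 M; free catalyst 240 mM; run made earlier
- autumn: solid reagent 0.480 M; free catalyst 160 mM; time 4.0 h
- spring: solid reagent 2.00 M; free catalyst 160 mM; time 4.0 h

amber run (percent of the left-handed substrate and right-handed substrate together charged)

| time / min | right-handed substrate / % | left-handed substrate / % |
|---|---|---|
| 3.00 | 49.0 | 50.4 |
| 10.0 | 49.7 | 49.4 |
| 15.0 | 49.3 | 47.8 |
| 25.0 | 47.9 | 46.3 |
| 40.0 | 48.3 | 43.9 |
| 50.0 | 48.4 | 44.4 |

(standard deviation of a reading: 0.5 percentage points)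

- which one finishes higher in excess of right-handed substrate over left-handed substrate among what is left of the two ("neither" within 2 percentage points) (autumn / spring / neither)
- excess of right-handed substrate over left-handed substrate among what is left of the two at the end, autumn
- excess of right-handed substrate over left-handed substrate among what is left of the two at the end, spring

- free catalyst is single-handed; left-handed substrate and right-handed substrate are mirror images of each other, charged as a racemate, each of them at the stated concentration
- given per volume of solution although it is solid: solid reagent
- what may be going on: partner + free catalyst + left-handed substrate -> free catalyst + left-handed product; 2 free catalyst -> spent catalyst; solid reagent <-> partner; partner + free catalyst + right-handed substrate -> free catalyst + right-handed product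
- at the start none of the solid reagent is in solution
- an excess is below zero if the other one leads
- no earlier run changes the charge of free catalyst; that part of a forecast is a guess

At 3.00 min the amber run shows nothing beyond the scatter. None of the solid reagent is in solution at the start, and I take its dissolving as the fast step, so partner soon holds one dissolved level while solid lies there. Over the last two amber readings, less of the left-handed substrate remains than of the right-handed, 88.3% of its charge against 96.7%. Left-handed substrate reads 43.9% and then 44.4%, a step inside the scatter of 0.5 percentage points, so these two readings show no stop, and the pairing of free catalyst into spent catalyst is what I watch next.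

Partner and free catalyst enter both product steps alike, so they cancel from the ratio of the two falls. I carry s, the selectivity factor, defined as the logarithm of the left-handed rest over the logarithm of the right-handed rest, here read as 3.71. The right-handed rest is then the left-handed rest to the power 1/s.

For autumn, catalyst charge times time is 3.20 times amber's. I allow for the pairing of free catalyst into spent catalyst by guessing that 0.5 of that counts. This leaves 81.9% of the left-handed substrate and 94.8% of the right-handed, an excess of 7.26%. The partner consumed is 0.186 M, less than the 0.480 M of solid charged, so I expect spring to match autumn.

The forecast says neither, with 9% (5.5% to 16%) for autumn and 9% (5.5% to 20%) for spring, higher than my excess; its ground is that “a saturated solution doesn't care how much solid is present”.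

The flask gives neither: 8.13% in autumn and 8.13% in spring.

    partner + free catalyst + left-handed substrate → free catalyst + left-handed product (k = 0.00420 M⁻² s⁻¹)
    2 free catalyst → spent catalyst (k = 0.00240 M⁻¹ s⁻¹)
    solid reagent ⇌ partner, rate k3*(cs3 - [partner]) while solid is left; crystals form when [partner] > cs3 (solubility = 0.130 M, k = 0.00310 s⁻¹)
    partner + free catalyst + right-handed substrate → free catalyst + right-handed product (k = 0.00140 M⁻² s⁻¹)

Autumn keeps 78% of its left-handed substrate, so s gives a right-handed rest of 93.6% and an excess of 8.91%; the flask has 92% and 8.13%. At 4.00 h, autumn holds 24.1% of its solid and spring 81.8%, with partner at 0.128 M and 0.128 M. The neighbour is spring read at 15 h. It keeps 68% of its left-handed substrate, so s gives 90.1% of the right-handed and an excess of 14.0%. The flask has 88% and 12.8%, with 75.9% of its solid reagent undissolved.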